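The leftover we follow is the partner still free when a feed stops. Counting one partner in each first product and 2 in each double product, the last readings put the dose used when the feed stops at 18.8% in Saturday's run and 19.2% in Tuesday's, though Tuesday's dose is 2.92 times as large. Their mean, 19.0%, we carry as the used share u, the part of the dose found in products when the feed stops. By hand this constancy is expected. Partner enters at a steady rate and suffers a pseudo-first-order loss to substrate, with rate constant k times substrate concentration S, so over a feed of length t_f the used share comes to k·S·t_f/2 while it stays small, and the dose cancels.

| flask | substrate | partner | remark | time |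
|---|---|---|---|---|
| Saturday's | 20 mM | 12 mM (fed, over 5.0 h) | run made earlier; the fed solution adds 0.10 times the starting volume |  |
| Tuesday's | 20 mM | 35 mM (fed, over 5.0 h) | run made earlier; the fed solution adds 0.10 times the starting volume |  |
| autumn | 20 mM | 10.0 mM (fed, over 5.0 h) | the fed solution adds 0.10 times the starting volume | 5.0 h |
| summer | 20 mM | 20.0 mM (fed, over 5.0 h) | the fed solution adds 0.10 times the starting volume | 5.0 h |
| winter | 20 mM | 24.0 mM (fed, over 5.0 h) | the fed solution adds 0.10 times the starting volume | 5.0 h |

- Saturday's (time / h: first product / %, double product / %): 0.417: 0, 0.2; 0.667: 0.6, 0.2; 1.00: 0.8, 0.4; 2.00: 2.6, 0; 3.00: 4.5, 0; 5.00: 11.3, 0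
- Tuesday's (time / h: first product / %, double product / %): 0.333: 0, 0; 1.00: 1.4, 0; 2.00: 5.5, 0.1; 2.50: 9.0, 0.1; 4.00: 20.0, 1.4; 5.00: 27.0, 3.3

(standard deviation of a reading: 0.3 percentage points)

- every charge counts on the volume at the start, and the solution that is fed holds the whole dose
- on the list of suspects stand: partner + double product -> tris adduct; substrate + partner -> first product; partner + tris adduct <-> tetra adduct; partner + first product -> double product

1. final first product, as a percentage of the substrate charged, for each flask in turn (autumn, summer, winter)

Turn the dose first. The share stays, so the partner found in products, per substrate charged, is u times the dose over the substrate charge. Double product needs partner and first product together, each proportional to the dose, so we scale Tuesday's 3.3% by the square of the dose and take off 2 times that. Our reckoning gives 8.97%, 16.9% and 19.7% for autumn, summer and winter.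

Turn the dilution next. With every concentration of summer's recipe cut by a factor 2, S falls by that factor and u with it, so the partner found in products should be 9.51% of the substrate charged.

The forecast, made from the same runs, stands at 9.3%, 16.9% and 19.8%, higher than ours in autumn, and says of the tris adduct: “Any tris adduct would be a tiny loss, so I ignore it.”

The flasks give 9.31%, 17.2% and 20.0%. Our autumn figure lies 0.34 percentage points below its flask.

    partner + double product → tris adduct (k = 1.00 M⁻¹ h⁻¹)
    substrate + partner → first product (k = 5.00 M⁻¹ h⁻¹)
    partner + tris adduct ⇌ tetra adduct (K = 160 M⁻¹, k = 6.30 M⁻¹ h⁻¹)
    partner + first product → double product (k = 3.00 M⁻¹ h⁻¹)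

In summer, first product grew from 5.35% at 2.50 h to 17.2% at 5.00 h while partner and substrate stood in the flask, at the end 81% of partner's charge and 81.7% of substrate's. Partner + first product ran behind that step, taking double product from 0.0907% to 1.09% over the same times, with tris adduct at 0.0142% at the end. Summer's uptake of 0.194 equiv is a used share of 19.4%, counted as u was but with the tris and tetra adducts added. At twice the dilution of summer, where the halved share gave 9.51% for the partner in products, first product stands at 9.96%.

The readings stem from a simulated flask on assumed constants; noise was put on by code.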